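The oxolane O–C9–C11–C12–C13 is not closed directly between its two fully substituted carbons. Because C13 also carries the CH2–O carbon C16, the hindered C9 hydroxyl is first bound to C16 by lactolisation, giving a six-membered 5-ethynyl-3,4-dihydro-2H-pyran in which C13 is planar. Epoxidation of this enol ether and copper-allenylidene ionisation of the propargylic C13–O bond then shift the ring oxygen from C16 to C13: a stereoconvergent six-to-five ring contraction that forms C13–O, sets quaternary C13 under ligand control and releases C16 as an aldehyde. Reduction and alkynol cycloisomerisation close the dihydrofuran; the decalin, with C5 and C10, comes from (+)-sclareolide.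

Key step: step 14

Remark: labdane numbering is used throughout (C1–C10 decalin, C11–C16 side chain, C17–C20 methyls; α is the face opposite the C10 methyl).
Assumption: one enantiomer of Ph-pybox is taken to be matched with the substrate in step 14; which one is not assigned in advance.

Step 1
Reactants: 1 (+)-sclareolide
Product: 2 methyl 13,14,15,16-tetranorlabd-8-en-12-oate
Conditions: MeOH, conc. H2SO4 (cat.), reflux
Reagents that add atoms: methanol, CO
Why: Acid-catalysed lactone methanolysis with E1 dehydration at C8 (Fischer-type esterification/elimination) should give, under the equilibrating conditions, the thermodynamically favoured tetrasubstituted Δ8 alkene while C5 and C10 stay untouched.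

Step 2
Reactants: 2 methyl 13,14,15,16-tetranorlabd-8-en-12-oate
Product: 3 13,14,15,16-tetranorlabd-8-en-12-ol
Conditions: LiAlH4, THF, 0 °C to rt
Reagents that add atoms: none
Why: Ester reduction with LiAlH4 gives the primary alcohol and leaves the tetrasubstituted alkene alone.

Step 3
Reactants: 3 13,14,15,16-tetranorlabd-8-en-12-ol
Product: 4 12-iodo-13,14,15,16-tetranorlabd-8-ene
Conditions: I2, PPh3, imidazole, CH2Cl2, 0 °C to rt
Reagents that add atoms: iodine, II
Why: Appel-type iodination converts the unhindered primary alcohol into the iodide under neutral conditions that do not move the alkene.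

Step 4
Reactants: 4 12-iodo-13,14,15,16-tetranorlabd-8-ene; 5 1-(trimethylsilyl)propyne
Product: 7 15-(trimethylsilyl)-16-norlabd-8-en-14-yne, via lithiated silylpropyne 6 (not isolated)
Conditions: 5, n-BuLi, THF, −78 to −20 °C; then 4, DMPU, −78 °C to rt
Reagents that add atoms: none
Why: SN2 alkylation of the propargylic lithium reagent by the primary iodide should occur at the CH2 terminus because the C-silyl group blocks the allenic position, adding C13–C15 in one operation.

Step 5
Reactants: 7 15-(trimethylsilyl)-16-norlabd-8-en-14-yne; 8 formaldehyde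
Product: 11 16-(tert-butyldimethylsilyloxy)-15-(trimethylsilyl)labd-8-en-14-yne (both C13 epimers), via allenylzinc bromide 9 (not isolated), via bromozinc alkoxide 10 (not isolated)
Conditions: n-BuLi, TMEDA, THF, −20 °C; ZnBr2, −78 °C; CH2O (gas, from paraformaldehyde), −78 to 0 °C; then TBSOTf, 0 °C
Reagents that add atoms: tert-butyldimethylsilyl triflate, CC(C)(C)[Si](C)(C)OS(=O)(=O)C(F)(F)F
Why: Propargylic lithiation, transmetalation to the allenylzinc and SE2′ addition to formaldehyde should give the branched homopropargylic alkoxide, which is silylated in the same flask; C13 is formed as both epimers on purpose, since it is made planar again in step 13.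

Step 6
Reactants: 11 16-(tert-butyldimethylsilyloxy)-15-(trimethylsilyl)labd-8-en-14-yne
Product: 12 16-(tert-butyldimethylsilyloxy)-15-(trimethylsilyl)labd-8-en-14-yn-7-one
Conditions: CrO3, 3,5-dimethylpyrazole, CH2Cl2, −20 °C
Reagents that add atoms: chromium trioxide, O=[Cr](=O)=O
Why: Chromium(VI)–pyrazole allylic oxidation attacks the ring methylene C7 next to the tetrasubstituted alkene and should give the 8-en-7-one, with the silyl ether, the silylalkyne and the tertiary propargylic C–H tolerated.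

Step 7
Reactants: 12 16-(tert-butyldimethylsilyloxy)-15-(trimethylsilyl)labd-8-en-14-yn-7-one
Product: 13 8α,9α-epoxy-16-(tert-butyldimethylsilyloxy)-15-(trimethylsilyl)labd-14-yn-7-one
Conditions: t-BuOOH, n-BuLi, THF, −78 to 0 °C
Reagents that add atoms: tert-butyl hydroperoxide, CC(C)(C)OO
Why: Weitz–Scheffer-type nucleophilic epoxidation with lithium tert-butyl peroxide should add to C9 from the α face, anti to the axial C10 methyl, so that the 8α,9α-epoxide fixes the later C9–O configuration, and the anhydrous base spares both silyl groups.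

Step 8
Reactants: 13 8α,9α-epoxy-16-(tert-butyldimethylsilyloxy)-15-(trimethylsilyl)labd-14-yn-7-one
Product: 15 7-acetoxy-8α,9α-epoxy-16-(tert-butyldimethylsilyloxy)-15-(trimethylsilyl)labd-6-en-14-yne, via lithium enolate 14 (not isolated)
Conditions: LiHMDS, THF, −78 °C; then Ac2O, −78 to 0 °C
Reagents that add atoms: acetic anhydride, CC(=O)OC(C)=O
Why: Because C8 is quaternary the ketone can enolise only towards C6, so kinetic deprotonation and O-acetylation of the lithium enolate give the Δ6 enol acetate regiospecifically.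

Step 9
Reactants: 15 7-acetoxy-8α,9α-epoxy-16-(tert-butyldimethylsilyloxy)-15-(trimethylsilyl)labd-6-en-14-yne
Product: 17 6β-acetoxy-8α,9α-epoxy-16-(tert-butyldimethylsilyloxy)-15-(trimethylsilyl)labd-14-yn-7-one, via bis-epoxide 16 (not isolated)
Conditions: DMDO, acetone/CH2Cl2, 0 °C; evaporate; then toluene, 110 °C
Reagents that add atoms: dimethyldioxirane, CC1(C)OO1
Why: DMDO should epoxidise the enol acetate from the α face (the β face is screened by the axial methyls on C4 and C10), and the thermal enol ester epoxide rearrangement, a 1,2-acyloxy shift with inversion at C6, should then give the 6β-acetoxy ketone.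

Step 10
Reactants: 17 6β-acetoxy-8α,9α-epoxy-16-(tert-butyldimethylsilyloxy)-15-(trimethylsilyl)labd-14-yn-7-one
Product: 18 6β-acetoxy-9α-hydroxy-16-(tert-butyldimethylsilyloxy)-15-(trimethylsilyl)labd-14-yn-7-one (8β-H)
Conditions: Cp2TiCl2, Zn, THF, rt; then 17, 2,4,6-collidine·HCl, −20 °C
Reagents that add atoms: none
Why: Titanocene(III) reductive opening of the α,β-epoxy ketone (C8–O homolysis, second electron transfer to the titanium enolate, protonation) keeps the oxygen on C9 in its α configuration and should set C8 as the equatorial 8α-methyl (8β-H) epimer on protonation or equilibration, while the ketone-activated epoxide is expected to react faster than the α′-acetoxy group.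

Step 11
Reactants: 18 6β-acetoxy-9α-hydroxy-16-(tert-butyldimethylsilyloxy)-15-(trimethylsilyl)labd-14-yn-7-one
Product: 19 6β-acetoxy-9α,16-dihydroxylabd-14-yn-7-one
Conditions: TBAF, AcOH, THF, 0 °C
Reagents that add atoms: none
Why: Fluoride-mediated desilylation buffered with acetic acid removes the O-TBS and C-TMS groups together without harming the acetate or dehydrating the β-hydroxy ketone.

Step 12
Reactants: 19 6β-acetoxy-9α,16-dihydroxylabd-14-yn-7-one
Product: 21 6β-acetoxy-9α,16-epoxy-16-hydroxylabd-14-yn-7-one (lactol), via hydroxy aldehyde 20 (not isolated)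
Conditions: DMP, pyridine, CH2Cl2, 0 °C to rt
Reagents that add atoms: none
Why: DMP oxidation of the primary alcohol gives the δ-hydroxy aldehyde, which should close at once to the six-membered lactol on the tertiary C9 hydroxyl (hemiacetalisation), so that the hindered oxygen is bound without any alkylation step.

Step 13
Reactants: 21 6β-acetoxy-9α,16-epoxy-16-hydroxylabd-14-yn-7-one
Product: 23 6β-acetoxy-9α,16-epoxylabd-13(16)-en-14-yn-7-one, via anomeric mesylate 22 (not isolated)
Conditions: MsCl, Et3N, CH2Cl2, −20 °C to rt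
Reagents that add atoms: none
Why: Anomeric mesylation followed by E2 loss of the acidic propargylic C13–H (lactol-to-glycal dehydration) should give the conjugated enyne enol ether, in which C13 is planar so that all lactol diastereomers converge.

Step 14
Reactants: 23 6β-acetoxy-9α,16-epoxylabd-13(16)-en-14-yn-7-one
Product: 25 (13R)-6β-acetoxy-9α,13-epoxy-7-oxolabd-14-yn-16-al, via epoxy acetal 24 (not isolated)
Conditions: DMDO (1.05 equiv), acetone/CH2Cl2, −78 °C; evaporate cold; then Cu(MeCN)4PF6 (5 mol %), Ph-pybox (6 mol %, the enantiomer that gives (13R)-25), i-Pr2NEt (0.2 equiv), THF, −20 to 0 °C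
Reagents that add atoms: dimethyldioxirane, CC1(C)OO1
Why: Proposed new method: DMDO epoxidises the electron-rich enol ether C16=C13 to the 13,16-epoxy acetal 24 (either face, which does not matter); copper(I) acetylide formation at C15 then expels the propargylic epoxide oxygen from C13 to give a copper allenylidene (Cu=C15=C14=C13), whose C16 hemiacetal alkoxide collapses to the aldehyde and hands the ring oxygen O9 over to C13, a net 1,2-shift of O9 that contracts the six-membered ring O9–C16–C13–C12–C11–C9 to the oxolane O9–C13–C12–C11–C9. The closest known reactions are the copper–pybox propargylic substitution of ethynyl epoxides and tertiary propargylic carbonates through copper allenylidenes, and the oxidative (thallium(III) or iodine(III)) ring contraction of glycals to 2,5-anhydro sugars. The oxolane closes by 5-exo attack of O9 on the planar allenylidene γ-carbon C13. C13 is the only new stereocentre: it is planar in the allenylidene, so both epoxide diastereomers converge, and its configuration is set by the chiral pybox ligand, helped by the slim ethynylcopper rod preferring the face next to quaternary C10. The step needs cleavage of C13–O and not of the anomeric C16–O bond of the epoxy acetal; the basic, Lewis-acid-free acetylide conditions should secure this, because only the acetylide can push out the propargylic oxygen.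

Step 15
Reactants: 25 (13R)-6β-acetoxy-9α,13-epoxy-7-oxolabd-14-yn-16-al
Product: 26 (13R)-6β-acetoxy-9α,13-epoxy-16-hydroxylabd-14-yn-7-one
Conditions: NaBH4, EtOH/CH2Cl2, −78 °C
Reagents that add atoms: none
Why: Borohydride reduction at −78 °C should be chemoselective for the aldehyde over the hindered, doubly flanked C7 ketone and the acetate.

Step 16
Reactants: 26 (13R)-6β-acetoxy-9α,13-epoxy-16-hydroxylabd-14-yn-7-one
Product: 27 (13R)-6β-acetoxy-9α,13:15,16-diepoxylabd-14-en-7-one (target)
Conditions: Mo(CO)6 (25 mol %), Et3N, Et2O, hν (350 nm) to preform (Et3N)Mo(CO)5; then 26, rt, dark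
Reagents that add atoms: none
Why: Alkynol cycloisomerisation through a molybdenum vinylidene (5-endo-dig attack of the C16 hydroxyl on C15) should give the 2,3-dihydrofuran without touching any stereocentre, and the amine-buffered medium protects the acid-labile spiro enol ether.

Compound list
1 | (+)-sclareolide (5α-H, 9α-H, 10β-CH3, 8α-O lactone) | C1C[C@@]3(C)OC(=O)C[C@@H]3[C@@]2(C)CCCC(C)(C)[C@H]12 | starting material
2 | methyl 13,14,15,16-tetranorlabd-8-en-12-oate | C1CC(C)=C(CC(=O)OC)[C@@]2(C)CCCC(C)(C)[C@H]12 | intermediate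
3 | 13,14,15,16-tetranorlabd-8-en-12-ol | C1CC(C)=C(CCO)[C@@]2(C)CCCC(C)(C)[C@H]12 | intermediate
4 | 12-iodo-13,14,15,16-tetranorlabd-8-ene | C1CC(C)=C(CCI)[C@@]2(C)CCCC(C)(C)[C@H]12 | intermediate
5 | 1-(trimethylsilyl)propyne | CC#C[Si](C)(C)C | starting material
6 | 3-lithio-1-(trimethylsilyl)propyne | [Li]CC#C[Si](C)(C)C | intermediate
7 | 15-(trimethylsilyl)-16-norlabd-8-en-14-yne | C1CC(C)=C(CCCC#C[Si](C)(C)C)[C@@]2(C)CCCC(C)(C)[C@H]12 | intermediate
8 | formaldehyde (monomer from paraformaldehyde) | C=O | starting material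
9 | [15-(trimethylsilyl)-16-norlabda-8,13,14-trien-15-yl]zinc bromide | C1CC(C)=C(CCC=C=C([Zn]Br)[Si](C)(C)C)[C@@]2(C)CCCC(C)(C)[C@H]12 | intermediate
10 | bromozinc alkoxide of 16-hydroxy-15-(trimethylsilyl)labd-8-en-14-yne (both C13 epimers) | C1CC(C)=C(CCC(CO[Zn]Br)C#C[Si](C)(C)C)[C@@]2(C)CCCC(C)(C)[C@H]12 | intermediate
11 | 16-(tert-butyldimethylsilyloxy)-15-(trimethylsilyl)labd-8-en-14-yne (both C13 epimers) | C1CC(C)=C(CCC(CO[Si](C)(C)C(C)(C)C)C#C[Si](C)(C)C)[C@@]2(C)CCCC(C)(C)[C@H]12 | intermediate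
12 | 16-(tert-butyldimethylsilyloxy)-15-(trimethylsilyl)labd-8-en-14-yn-7-one | C1C(=O)C(C)=C(CCC(CO[Si](C)(C)C(C)(C)C)C#C[Si](C)(C)C)[C@@]2(C)CCCC(C)(C)[C@H]12 | intermediate
13 | 8α,9α-epoxy-16-(tert-butyldimethylsilyloxy)-15-(trimethylsilyl)labd-14-yn-7-one | C1C(=O)[C@@]3(C)O[C@@]3(CCC(CO[Si](C)(C)C(C)(C)C)C#C[Si](C)(C)C)[C@@]2(C)CCCC(C)(C)[C@H]12 | intermediate
14 | lithium Δ6-enolate of 13 | C1=C(O[Li])[C@@]3(C)O[C@@]3(CCC(CO[Si](C)(C)C(C)(C)C)C#C[Si](C)(C)C)[C@@]2(C)CCCC(C)(C)[C@H]12 | intermediate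
15 | 7-acetoxy-8α,9α-epoxy-16-(tert-butyldimethylsilyloxy)-15-(trimethylsilyl)labd-6-en-14-yne | C1=C(OC(C)=O)[C@@]3(C)O[C@@]3(CCC(CO[Si](C)(C)C(C)(C)C)C#C[Si](C)(C)C)[C@@]2(C)CCCC(C)(C)[C@H]12 | intermediate
16 | 7β-acetoxy-6α,7α:8α,9α-diepoxy-16-(tert-butyldimethylsilyloxy)-15-(trimethylsilyl)labd-14-yne | O4[C@H]1[C@]4(OC(C)=O)[C@@]3(C)O[C@@]3(CCC(CO[Si](C)(C)C(C)(C)C)C#C[Si](C)(C)C)[C@@]2(C)CCCC(C)(C)[C@H]12 | intermediate
17 | 6β-acetoxy-8α,9α-epoxy-16-(tert-butyldimethylsilyloxy)-15-(trimethylsilyl)labd-14-yn-7-one | CC(=O)O[C@@H]1C(=O)[C@@]3(C)O[C@@]3(CCC(CO[Si](C)(C)C(C)(C)C)C#C[Si](C)(C)C)[C@@]2(C)CCCC(C)(C)[C@H]12 | intermediate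
18 | 6β-acetoxy-9α-hydroxy-16-(tert-butyldimethylsilyloxy)-15-(trimethylsilyl)labd-14-yn-7-one (8β-H, 8α-CH3) | CC(=O)O[C@@H]1C(=O)[C@@H](C)[C@](O)(CCC(CO[Si](C)(C)C(C)(C)C)C#C[Si](C)(C)C)[C@@]2(C)CCCC(C)(C)[C@H]12 | intermediate
19 | 6β-acetoxy-9α,16-dihydroxylabd-14-yn-7-one | CC(=O)O[C@@H]1C(=O)[C@@H](C)[C@](O)(CCC(CO)C#C)[C@@]2(C)CCCC(C)(C)[C@H]12 | intermediate
20 | 6β-acetoxy-9α-hydroxy-7-oxolabd-14-yn-16-al | CC(=O)O[C@@H]1C(=O)[C@@H](C)[C@](O)(CCC(C=O)C#C)[C@@]2(C)CCCC(C)(C)[C@H]12 | intermediate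
21 | 6β-acetoxy-9α,16-epoxy-16-hydroxylabd-14-yn-7-one (lactol, mixture at C13 and C16) | CC(=O)O[C@@H]1C(=O)[C@@H](C)[C@]2(CCC(C#C)C(O)O2)[C@@]2(C)CCCC(C)(C)[C@H]12 | intermediate
22 | 16-O-methanesulfonate of lactol 21 | CC(=O)O[C@@H]1C(=O)[C@@H](C)[C@]2(CCC(C#C)C(OS(C)(=O)=O)O2)[C@@]2(C)CCCC(C)(C)[C@H]12 | intermediate
23 | 6β-acetoxy-9α,16-epoxylabd-13(16)-en-14-yn-7-one (spiro 5-ethynyl-3,4-dihydro-2H-pyran) | CC(=O)O[C@@H]1C(=O)[C@@H](C)[C@]2(CCC(C#C)=CO2)[C@@]2(C)CCCC(C)(C)[C@H]12 | intermediate
24 | 6β-acetoxy-9α,16:13,16-diepoxylabd-14-yn-7-one (epoxy acetal, both epoxide faces) | CC(=O)O[C@@H]1C(=O)[C@@H](C)[C@]2(CCC3(C#C)OC3O2)[C@@]2(C)CCCC(C)(C)[C@H]12 | intermediate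
25 | (13R)-6β-acetoxy-9α,13-epoxy-7-oxolabd-14-yn-16-al | CC(=O)O[C@@H]1C(=O)[C@@H](C)[C@]2(CC[C@](C=O)(C#C)O2)[C@@]2(C)CCCC(C)(C)[C@H]12 | intermediate
26 | (13R)-6β-acetoxy-9α,13-epoxy-16-hydroxylabd-14-yn-7-one | CC(=O)O[C@@H]1C(=O)[C@@H](C)[C@]2(CC[C@](CO)(C#C)O2)[C@@]2(C)CCCC(C)(C)[C@H]12 | intermediate
27 | (13R)-6β-acetoxy-9α,13:15,16-diepoxylabd-14-en-7-one | CC(=O)O[C@@H]1C(=O)[C@@H](C)[C@]2(CC[C@]3(C=COC3)O2)[C@@]2(C)CCCC(C)(C)[C@H]12 | target

Total step count: 16. Longest linear sequence: 16 steps from (+)-sclareolide 1.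

Steps most likely to fail

Step 14 (Proposed new method). The epoxy acetal may ionise at its anomeric C16–O bond before the copper acetylide forms; the resulting oxocarbenium ion would then undergo 1,2-shift of the ethynyl group or of ring carbon C12, or be captured by adventitious nucleophiles. Ligand control at C13 may also be weak. The fallback uses the known hypervalent-iodine oxidative ring contraction of glycals and sets out from enyne glycal 23. [Hydroxy(tosyloxy)iodo]benzene in wet acetonitrile at −20 °C adds iodine(III) to C13 and water to C16. Loss of iodobenzene from C13 with participation of the antiperiplanar ring oxygen then contracts the six-membered ring and should give aldehyde 25 together with its C13 epimer, (13S)-6β-acetoxy-9α,13-epoxy-7-oxolabd-14-yn-16-al F1, which is removed by chromatography. The route is rejoined at 25.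

Step 10. Single-electron reduction may also cleave the α′-acetoxy group at C6, or the new β-hydroxy ketone may dehydrate to the enone. The fallback changes the order of events and sets out from epoxy ketone 13. Samarium diiodide in THF/MeOH at −78 °C opens the epoxy ketone to the 9α-hydroxy ketone F2. TMSOTf with 2,6-lutidine gives the 9-O-trimethylsilyl ether F3. LiHMDS at −78 °C forms the kinetic C6 lithium enolate F4, which Ac2O converts into the enol acetate F5. DMDO then gives the 6α,7α-epoxide F6, which on heating in toluene rearranges to the 6β-acetoxy ketone F7. TBAF/AcOH removes all three silyl groups and returns the route at 19.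

Step 16. The amine and the metal may epimerise the axial C6 acetate or open the β-alkoxy ketone by retro-oxa-Michael reaction, and vinylidene formation may be slow at the hindered tertiary propargylic ether. The fallback sets out from alcohol 26. Ruthenium-catalysed anti-Markovnikov hydration of the terminal alkyne (CpRu(MeCN)3PF6 with a bipyridyl ligand, aqueous acetone, 50 °C) should give the aldehyde F8, which closes onto the C16 hydroxyl to the 15-hydroxy lactol F9. MsCl and Et3N at −20 °C convert it through the anomeric mesylate F10 into the enol ether, and the route ends at 27.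

Further compounds
F1 | step 14 | (13S)-6β-acetoxy-9α,13-epoxy-7-oxolabd-14-yn-16-al | CC(=O)O[C@@H]1C(=O)[C@@H](C)[C@]2(CC[C@@](C=O)(C#C)O2)[C@@]2(C)CCCC(C)(C)[C@H]12
F2 | step 10 | 9α-hydroxy-16-(tert-butyldimethylsilyloxy)-15-(trimethylsilyl)labd-14-yn-7-one (8β-H) | C1C(=O)[C@@H](C)[C@](O)(CCC(CO[Si](C)(C)C(C)(C)C)C#C[Si](C)(C)C)[C@@]2(C)CCCC(C)(C)[C@H]12
F3 | step 10 | 9α-(trimethylsilyloxy)-16-(tert-butyldimethylsilyloxy)-15-(trimethylsilyl)labd-14-yn-7-one | C1C(=O)[C@@H](C)[C@](O[Si](C)(C)C)(CCC(CO[Si](C)(C)C(C)(C)C)C#C[Si](C)(C)C)[C@@]2(C)CCCC(C)(C)[C@H]12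
F4 | step 10 | lithium Δ6-enolate of F3 | C1=C(O[Li])[C@@H](C)[C@](O[Si](C)(C)C)(CCC(CO[Si](C)(C)C(C)(C)C)C#C[Si](C)(C)C)[C@@]2(C)CCCC(C)(C)[C@H]12
F5 | step 10 | 7-acetoxy-9α-(trimethylsilyloxy)-16-(tert-butyldimethylsilyloxy)-15-(trimethylsilyl)labd-6-en-14-yne | C1=C(OC(C)=O)[C@@H](C)[C@](O[Si](C)(C)C)(CCC(CO[Si](C)(C)C(C)(C)C)C#C[Si](C)(C)C)[C@@]2(C)CCCC(C)(C)[C@H]12
F6 | step 10 | 7β-acetoxy-6α,7α-epoxy-9α-(trimethylsilyloxy)-16-(tert-butyldimethylsilyloxy)-15-(trimethylsilyl)labd-14-yne | O4[C@H]1[C@]4(OC(C)=O)[C@@H](C)[C@](O[Si](C)(C)C)(CCC(CO[Si](C)(C)C(C)(C)C)C#C[Si](C)(C)C)[C@@]2(C)CCCC(C)(C)[C@H]12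
F7 | step 10 | 6β-acetoxy-9α-(trimethylsilyloxy)-16-(tert-butyldimethylsilyloxy)-15-(trimethylsilyl)labd-14-yn-7-one | CC(=O)O[C@@H]1C(=O)[C@@H](C)[C@](O[Si](C)(C)C)(CCC(CO[Si](C)(C)C(C)(C)C)C#C[Si](C)(C)C)[C@@]2(C)CCCC(C)(C)[C@H]12
F8 | step 16 | (13R)-6β-acetoxy-9α,13-epoxy-16-hydroxy-7-oxolabdan-15-al | CC(=O)O[C@@H]1C(=O)[C@@H](C)[C@]2(CC[C@](CO)(CC=O)O2)[C@@]2(C)CCCC(C)(C)[C@H]12
F9 | step 16 | (13R)-6β-acetoxy-9α,13:15,16-diepoxy-15-hydroxylabdan-7-one (lactol, both C15 epimers) | CC(=O)O[C@@H]1C(=O)[C@@H](C)[C@]2(CC[C@]3(CC(O)OC3)O2)[C@@]2(C)CCCC(C)(C)[C@H]12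
F10 | step 16 | 15-O-methanesulfonate of lactol F9 | CC(=O)O[C@@H]1C(=O)[C@@H](C)[C@]2(CC[C@]3(CC(OS(C)(=O)=O)OC3)O2)[C@@]2(C)CCCC(C)(C)[C@H]12
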